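**Plan**

- Cuts: the two MOM ethers; the O1–C2 bond twice (as the final aryl ether, and one oxidation level higher as the lactone C–O bond of the key step); the C3=C4 bond (Perkin condensation), which separates a ring A salicylaldehyde from a ring B arylacetic acid; the C8–prenyl and aryl–CHO bonds of ring A; the pyran ring and the homologating carbon of ring B.
- Enabling feature: C3 sits between the C4 methylene and the O1-bound C2 of ring C, so the 3-aryl-chroman-2-one form of ring C is a redox isomer of a 2-aryl enal (C2 as aldehyde, C3=C4) that carries the C8a phenol.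
- Forward order: the pyran of ring B is made first; rings A and B are joined through C3=C4 as a 3-arylcoumarin, which is reduced to the lactol/enal level; ring C is closed as the (S)-lactone in the key step, opened by hydride and closed for good as the ether by a Mitsunobu reaction; the MOM ethers come off last.
- Stereochemistry: the only stereocentre, C3 (S), comes from carbene-catalyst-controlled protonation in the key step; it stops being enolisable one step later and is not touched again.

Key step: step 12

Assumption: the sense of induction of the aminoindanol-derived triazolium salt on this substrate class cannot be predicted with certainty; the (5aS,10bR) antipode is written, and its mirror image would be used if a pilot run delivers the (R)-lactone.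

**Route**

Step 1
Reactants: 1 resorcinol
Product: 2 1,3-bis(methoxymethoxy)benzene
Conditions: NaH, MOMCl, DMF, 0 °C → rt
Reagents that add atoms: chloromethyl methyl ether (MOMCl), COCCl
Why: Williamson-type O-alkylation of the resorcinol dianion with the reactive α-chloro ether caps both phenols as MOM ethers, which then serve as ortho-directing groups.

Step 2
Reactants: 2 1,3-bis(methoxymethoxy)benzene; 3 prenyl bromide
Product: 5 1,3-bis(methoxymethoxy)-2-(3-methylbut-2-en-1-yl)benzene, via 2-lithio-1,3-bis(methoxymethoxy)benzene 4 (not isolated)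
Conditions: n-BuLi, THF, 0 °C → rt; CuI (10 mol%), then prenyl bromide, −78 °C → rt
Reagents that add atoms: none
Why: Directed ortho-metalation occurs at the position flanked by both MOM ethers, and copper-assisted SN2 allylic substitution of the aryllithium on prenyl bromide should install the linear prenyl group.

Step 3
Reactants: 5 1,3-bis(methoxymethoxy)-2-(3-methylbut-2-en-1-yl)benzene
Product: 7 2,4-bis(methoxymethoxy)-3-(3-methylbut-2-en-1-yl)benzaldehyde, via C4 aryllithium 6 (not isolated)
Conditions: n-BuLi, TMEDA, THF, −20 → 0 °C; DMF, −78 °C → rt; H2O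
Reagents that add atoms: N,N-dimethylformamide (DMF), CN(C)C=O
Why: A second directed ortho-metalation at the remaining position ortho to a MOM ether (both are equivalent by symmetry), followed by formylation with DMF, places the aldehyde next to one oxygen with the prenyl group between both oxygens.

Step 4
Reactants: 7 2,4-bis(methoxymethoxy)-3-(3-methylbut-2-en-1-yl)benzaldehyde
Product: 8 2,4-dihydroxy-3-(3-methylbut-2-en-1-yl)benzaldehyde
Conditions: 3 M HCl (aq.), MeOH, rt
Reagents that add atoms: none
Why: Acid-catalysed acetal exchange with methanol removes both MOM ethers, and the low temperature should keep the prenyl group from cyclising onto the neighbouring phenols.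

Step 5
Reactants: 8 2,4-dihydroxy-3-(3-methylbut-2-en-1-yl)benzaldehyde
Product: 9 2-hydroxy-4-(methoxymethoxy)-3-(3-methylbut-2-en-1-yl)benzaldehyde
Conditions: MOMCl (1.05 equiv), K2CO3, acetone, 0 °C → rt
Reagents that add atoms: chloromethyl methyl ether (MOMCl), COCCl
Why: Selective O-alkylation is expected because the 2-OH is held in a hydrogen bond to the aldehyde and is far less nucleophilic than the 4-OH, so only the future C7 oxygen is capped.

Step 6
Reactants: 10 2,4-dihydroxybenzaldehyde; 11 3-methylbut-2-enal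
Product: 12 5-hydroxy-2,2-dimethyl-2H-chromene-6-carbaldehyde
Conditions: ethylenediammonium diacetate (10 mol%), toluene, reflux
Reagents that add atoms: none
Why: Knoevenagel-type condensation at the carbon between the two oxygens gives an ortho-quinone methide that closes by oxa-6π electrocyclisation through the non-chelated 4-OH, a standard chromene annulation that fixes the ring B substitution pattern.

Step 7
Reactants: 12 5-hydroxy-2,2-dimethyl-2H-chromene-6-carbaldehyde
Product: 13 5-(methoxymethoxy)-2,2-dimethyl-2H-chromene-6-carbaldehyde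
Conditions: NaH, MOMCl, DMF, 0 °C → rt
Reagents that add atoms: chloromethyl methyl ether (MOMCl), COCCl
Why: O-alkylation of the chelated phenol after full deprotonation protects the ring B oxygen that would otherwise compete for the acyl azolium in the key step.

Step 8
Reactants: 13 5-(methoxymethoxy)-2,2-dimethyl-2H-chromene-6-carbaldehyde
Product: 15 2-[5-(methoxymethoxy)-2,2-dimethyl-2H-chromen-6-yl]acetonitrile, via N-(1-tosylvinyl)formamide 14 (not isolated)
Conditions: TosMIC, KOt-Bu, DME, −40 °C; then MeOH, reflux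
Reagents that add atoms: p-toluenesulfonylmethyl isocyanide (TosMIC), Cc1ccc(cc1)S(=O)(=O)C[N+]#[C-]
Why: TosMIC reductive cyanation (van Leusen reaction) homologates the aryl aldehyde by one carbon, since the TosMIC anion adds to the aldehyde and ring-opens to the N-(1-tosylvinyl)formamide, from which methoxide removes the formyl group and sulfinate is eliminated to leave the arylacetonitrile.

Step 9
Reactants: 15 2-[5-(methoxymethoxy)-2,2-dimethyl-2H-chromen-6-yl]acetonitrile
Product: 16 2-[5-(methoxymethoxy)-2,2-dimethyl-2H-chromen-6-yl]acetic acid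
Conditions: KOH, EtOH/H2O, reflux; then cold 1 M HCl to pH 4
Reagents that add atoms: water, O
Why: Alkaline nitrile hydrolysis via the amide gives the arylacetic acid, and both the MOM ether and the chromene tolerate hot aqueous alkali.

Step 10
Reactants: 9 2-hydroxy-4-(methoxymethoxy)-3-(3-methylbut-2-en-1-yl)benzaldehyde; 16 2-[5-(methoxymethoxy)-2,2-dimethyl-2H-chromen-6-yl]acetic acid
Product: 17 7-(methoxymethoxy)-3-[5-(methoxymethoxy)-2,2-dimethyl-2H-chromen-6-yl]-8-(3-methylbut-2-en-1-yl)-2H-chromen-2-one
Conditions: Ac2O, Et3N, 110 °C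
Reagents that add atoms: none
Why: In this Perkin–Oglialoro condensation the mixed anhydride of 16 acylates the phenol, and intramolecular aldol condensation then forms C3=C4 and delivers the 3-arylcoumarin in one operation.

Step 11
Reactants: 17 7-(methoxymethoxy)-3-[5-(methoxymethoxy)-2,2-dimethyl-2H-chromen-6-yl]-8-(3-methylbut-2-en-1-yl)-2H-chromen-2-one
Product: 18 7-(methoxymethoxy)-3-[5-(methoxymethoxy)-2,2-dimethyl-2H-chromen-6-yl]-8-(3-methylbut-2-en-1-yl)-2H-chromen-2-ol
Conditions: i-Bu2AlH (1.1 equiv), CH2Cl2, −78 °C; aq. potassium sodium tartrate; used crude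
Reagents that add atoms: none
Why: Partial lactone reduction with one hydride at −78 °C stops at the aluminium lactolate, a known route from coumarins to 2H-chromen-2-ols, and gives the ring-closed tautomer of the (Z)-2-hydroxy-α-arylcinnamaldehyde.

Step 12
Reactants: 18 7-(methoxymethoxy)-3-[5-(methoxymethoxy)-2,2-dimethyl-2H-chromen-6-yl]-8-(3-methylbut-2-en-1-yl)-2H-chromen-2-ol
Product: 20 (S)-7-(methoxymethoxy)-3-[5-(methoxymethoxy)-2,2-dimethyl-2H-chromen-6-yl]-8-(3-methylbut-2-en-1-yl)chroman-2-one, via (Z)-enal 19 (not isolated)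
Conditions: (5aS,10bR)-2-mesityl-5a,10b-dihydro-4H,6H-indeno[2,1-b][1,2,4]triazolo[4,3-d][1,4]oxazin-2-ium chloride (10 mol%), i-Pr2NEt (20 mol%), toluene, 0 °C → rt, argon; AcOH quench
Reagents that add atoms: none
Why: Proposed new method: base opens lactol 18 to the (Z)-enal 19, the carbene adds to the aldehyde to give the enaminol (acyl anion equivalent), its homoenolate is protonated at C4 (which erases the alkene geometry), and the resulting α-aryl azolium enolate is protonated at C3 before the acyl azolium is captured by the C8a phenoxide, releasing the carbene. The closest known reactions are the carbene-catalysed internal redox lactonisation of 2-hydroxycinnamaldehydes to dihydrocoumarins and the enantioselective protonation of α-aryl azolium enolates generated from ketenes or α-haloaldehydes; merging the two on an α-aryl enal is the untested part. Ring C closes by 6-exo-trig acyl transfer to O1. The C3 stereocentre is set by catalyst control, because the aminoindanol backbone and the N-mesityl group shield one face of the azolium enolate so that the proton, relayed by the substrate phenol or the ammonium salt, arrives on the open face to give the (S)-lactone. The step needs C4 protonation to outrun acyloin-type and oxidative pathways and needs the C8a oxygen to be the only acyl acceptor: the MOM ether on the ring B oxygen blocks the competing five-membered benzofuranone closure, the free phenol sits in reach of the acyl carbon, and the weak base, low temperature and acidic quench should protect the enolisable α-aryl lactone from racemisation.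

Step 13
Reactants: 20 (S)-7-(methoxymethoxy)-3-[5-(methoxymethoxy)-2,2-dimethyl-2H-chromen-6-yl]-8-(3-methylbut-2-en-1-yl)chroman-2-one
Product: 21 (S)-3-[2-hydroxy-4-(methoxymethoxy)-3-(3-methylbut-2-en-1-yl)phenyl]-2-[5-(methoxymethoxy)-2,2-dimethyl-2H-chromen-6-yl]propan-1-ol
Conditions: LiBH4, THF, 0 °C; then H2O
Reagents that add atoms: none
Why: Borohydride reduction of the activated aryl lactone to the primary alcohol and phenol is fast at 0 °C and, being essentially non-basic, should leave C3 intact, after which C3 is no longer enolisable.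

Step 14
Reactants: 21 (S)-3-[2-hydroxy-4-(methoxymethoxy)-3-(3-methylbut-2-en-1-yl)phenyl]-2-[5-(methoxymethoxy)-2,2-dimethyl-2H-chromen-6-yl]propan-1-ol
Product: 22 (S)-7-(methoxymethoxy)-3-[5-(methoxymethoxy)-2,2-dimethyl-2H-chromen-6-yl]-8-(3-methylbut-2-en-1-yl)chroman
Conditions: PPh3, DIAD, THF, 0 °C → rt
Reagents that add atoms: none
Why: Intramolecular Mitsunobu etherification (6-exo-tet attack of the only free phenol on the activated primary carbon) closes ring C without involving C3, as is standard in isoflavan synthesis.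

Step 15
Reactants: 22 (S)-7-(methoxymethoxy)-3-[5-(methoxymethoxy)-2,2-dimethyl-2H-chromen-6-yl]-8-(3-methylbut-2-en-1-yl)chroman
Product: 23 (S)-3-(5-hydroxy-2,2-dimethyl-2H-chromen-6-yl)-8-(3-methylbut-2-en-1-yl)chroman-7-ol
Conditions: 3 M HCl (aq.), MeOH, rt → 40 °C
Reagents that add atoms: none
Why: Acid-catalysed acetal cleavage of the two aryl MOM ethers under mild methanolic HCl, conditions that prenyl phenols and 2,2-dimethylchromenes normally tolerate, should release the target.

**Compound list**

1 | resorcinol | Oc1cccc(O)c1 | starting material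
2 | 1,3-bis(methoxymethoxy)benzene | COCOc1cccc(OCOC)c1 | intermediate
3 | prenyl bromide (1-bromo-3-methylbut-2-ene) | CC(C)=CCBr | starting material
4 | 2-lithio-1,3-bis(methoxymethoxy)benzene | [Li]c1c(OCOC)cccc1OCOC | intermediate
5 | 1,3-bis(methoxymethoxy)-2-(3-methylbut-2-en-1-yl)benzene | COCOc1cccc(OCOC)c1CC=C(C)C | intermediate
6 | 4-lithio-1,3-bis(methoxymethoxy)-2-(3-methylbut-2-en-1-yl)benzene | [Li]c1ccc(OCOC)c(CC=C(C)C)c1OCOC | intermediate
7 | 2,4-bis(methoxymethoxy)-3-(3-methylbut-2-en-1-yl)benzaldehyde | O=Cc1ccc(OCOC)c(CC=C(C)C)c1OCOC | intermediate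
8 | 2,4-dihydroxy-3-(3-methylbut-2-en-1-yl)benzaldehyde | O=Cc1ccc(O)c(CC=C(C)C)c1O | intermediate
9 | 2-hydroxy-4-(methoxymethoxy)-3-(3-methylbut-2-en-1-yl)benzaldehyde | O=Cc1ccc(OCOC)c(CC=C(C)C)c1O | intermediate
10 | 2,4-dihydroxybenzaldehyde | O=Cc1ccc(O)cc1O | starting material
11 | 3-methylbut-2-enal | CC(C)=CC=O | starting material
12 | 5-hydroxy-2,2-dimethyl-2H-chromene-6-carbaldehyde | O=Cc1ccc2c(c1O)C=CC(C)(C)O2 | intermediate
13 | 5-(methoxymethoxy)-2,2-dimethyl-2H-chromene-6-carbaldehyde | O=Cc1ccc2c(c1OCOC)C=CC(C)(C)O2 | intermediate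
14 | N-{2-[5-(methoxymethoxy)-2,2-dimethyl-2H-chromen-6-yl]-1-tosylvinyl}formamide | O=CNC(=Cc1ccc2c(c1OCOC)C=CC(C)(C)O2)S(=O)(=O)c1ccc(C)cc1 | intermediate
15 | 2-[5-(methoxymethoxy)-2,2-dimethyl-2H-chromen-6-yl]acetonitrile | N#CCc1ccc2c(c1OCOC)C=CC(C)(C)O2 | intermediate
16 | 2-[5-(methoxymethoxy)-2,2-dimethyl-2H-chromen-6-yl]acetic acid | OC(=O)Cc1ccc2c(c1OCOC)C=CC(C)(C)O2 | intermediate
17 | 7-(methoxymethoxy)-3-[5-(methoxymethoxy)-2,2-dimethyl-2H-chromen-6-yl]-8-(3-methylbut-2-en-1-yl)-2H-chromen-2-one | CC(C)=CCc1c(OCOC)ccc2c1OC(=O)C(c1ccc3c(c1OCOC)C=CC(C)(C)O3)=C2 | intermediate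
18 | 7-(methoxymethoxy)-3-[5-(methoxymethoxy)-2,2-dimethyl-2H-chromen-6-yl]-8-(3-methylbut-2-en-1-yl)-2H-chromen-2-ol (lactol, either configuration at C2) | CC(C)=CCc1c(OCOC)ccc2c1OC(O)C(c1ccc3c(c1OCOC)C=CC(C)(C)O3)=C2 | intermediate
19 | (Z)-3-[2-hydroxy-4-(methoxymethoxy)-3-(3-methylbut-2-en-1-yl)phenyl]-2-[5-(methoxymethoxy)-2,2-dimethyl-2H-chromen-6-yl]acrylaldehyde | O=C/C(c1ccc2c(c1OCOC)C=CC(C)(C)O2)=C\c1ccc(OCOC)c(CC=C(C)C)c1O | intermediate
20 | (S)-7-(methoxymethoxy)-3-[5-(methoxymethoxy)-2,2-dimethyl-2H-chromen-6-yl]-8-(3-methylbut-2-en-1-yl)chroman-2-one | CC(C)=CCc1c(OCOC)ccc2c1OC(=O)[C@H](c1ccc3c(c1OCOC)C=CC(C)(C)O3)C2 | intermediate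
21 | (S)-3-[2-hydroxy-4-(methoxymethoxy)-3-(3-methylbut-2-en-1-yl)phenyl]-2-[5-(methoxymethoxy)-2,2-dimethyl-2H-chromen-6-yl]propan-1-ol | OC[C@H](c1ccc2c(c1OCOC)C=CC(C)(C)O2)Cc1ccc(OCOC)c(CC=C(C)C)c1O | intermediate
22 | (S)-7-(methoxymethoxy)-3-[5-(methoxymethoxy)-2,2-dimethyl-2H-chromen-6-yl]-8-(3-methylbut-2-en-1-yl)chroman | CC(C)=CCc1c(OCOC)ccc2c1OC[C@H](c1ccc3c(c1OCOC)C=CC(C)(C)O3)C2 | intermediate
23 | (S)-3-(5-hydroxy-2,2-dimethyl-2H-chromen-6-yl)-8-(3-methylbut-2-en-1-yl)chroman-7-ol | CC(C)=CCc1c(O)ccc2c1OC[C@H](c1ccc3c(c1O)C=CC(C)(C)O3)C2 | target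

**Step count**

Total: 15 steps. Longest linear sequence: 11 steps (steps 1–5 and 10–15, from resorcinol); the ring B branch (steps 6–9) joins at step 10.

**Steps most likely to fail**

1. Step 12. The protonation at C3 may show poor facial selectivity, the hindered α-aryl enaminol may turn over slowly, or the lactone may lose configuration under the basic conditions. The fallback sets the stereocentre by oxazolidinone-auxiliary enolate alkylation, the standard entry to isoflavans; it sets out from aldehyde 9 and acid 16 and comes back at diol 21. Aldehyde 9 is O-allylated (allyl bromide, K2CO3, DMF) to 2-(allyloxy)-4-(methoxymethoxy)-3-(3-methylbut-2-en-1-yl)benzaldehyde F1, reduced (NaBH4, MeOH, 0 °C) to [2-(allyloxy)-4-(methoxymethoxy)-3-(3-methylbut-2-en-1-yl)phenyl]methanol F2 and brominated (PPh3, CBr4, CH2Cl2, 0 °C) to 2-(allyloxy)-1-(bromomethyl)-4-(methoxymethoxy)-3-(3-methylbut-2-en-1-yl)benzene F3. Acid 16 is coupled with (S)-4-benzyloxazolidin-2-one (pivaloyl chloride, Et3N, LiCl, THF) to (S)-4-benzyl-3-{2-[5-(methoxymethoxy)-2,2-dimethyl-2H-chromen-6-yl]acetyl}oxazolidin-2-one F4. Deprotonation with NaN(SiMe3)2 (THF, −78 °C) and alkylation with F3 on the enolate face remote from the benzyl group should give (S)-4-benzyl-3-{(S)-3-[2-(allyloxy)-4-(methoxymethoxy)-3-(3-methylbut-2-en-1-yl)phenyl]-2-[5-(methoxymethoxy)-2,2-dimethyl-2H-chromen-6-yl]propanoyl}oxazolidin-2-one F5. LiBH4 (THF, H2O, 0 °C) then cleaves the auxiliary to (S)-3-[2-(allyloxy)-4-(methoxymethoxy)-3-(3-methylbut-2-en-1-yl)phenyl]-2-[5-(methoxymethoxy)-2,2-dimethyl-2H-chromen-6-yl]propan-1-ol F6, and Pd(PPh3)4 with morpholine (THF, rt) removes the allyl group to give 21, from which steps 14 and 15 follow unchanged.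

2. Step 11. The aluminium lactolate may collapse (aryloxide is a good leaving group) and be reduced further to the allylic diol, and the lactol may dehydrate or dimerise on handling. The fallback builds the lactol oxidation level directly by enamine condensation instead of lactone reduction; it sets out from nitrile 15 and aldehyde 9 and comes back at lactol 18. Nitrile 15 is reduced with i-Bu2AlH (toluene, −78 °C; buffered aqueous work-up) to 2-[5-(methoxymethoxy)-2,2-dimethyl-2H-chromen-6-yl]acetaldehyde F7, which is condensed with morpholine (toluene, molecular sieves) to (E)-4-{2-[5-(methoxymethoxy)-2,2-dimethyl-2H-chromen-6-yl]vinyl}morpholine F8. F8 and salicylaldehyde 9 in toluene should give, by C-attack of the enamine on the aldehyde, closure of the phenol onto the iminium ion and loss of water, 4-{7-(methoxymethoxy)-3-[5-(methoxymethoxy)-2,2-dimethyl-2H-chromen-6-yl]-8-(3-methylbut-2-en-1-yl)-2H-chromen-2-yl}morpholine F9 (the classical 2-morpholinoisoflav-3-ene construction). Hydrolysis of this aminal on wet silica gel or with dilute aqueous oxalic acid gives 18.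

3. Step 3. Deprotonation may occur at the benzylic–allylic methylene flanked by both MOM ethers instead of at the ring, giving the wrong anion or mixtures. The fallback introduces the prenyl group into an aldehyde that is already in place; it sets out from 2,4-dihydroxybenzaldehyde 10 and prenyl bromide 3 and comes back at 8, so that steps 1–4 are bypassed. C-alkylation of the phenoxide of 10 with 3 in aqueous KOH at room temperature attacks the carbon between the two oxygens and, after chromatographic removal of the C5- and O-alkylated isomers, leads directly to 8. No compound outside the list is formed (entry F0).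

**Further compounds**

F1 | step 12 | 2-(allyloxy)-4-(methoxymethoxy)-3-(3-methylbut-2-en-1-yl)benzaldehyde | O=Cc1ccc(OCOC)c(CC=C(C)C)c1OCC=C
F2 | step 12 | [2-(allyloxy)-4-(methoxymethoxy)-3-(3-methylbut-2-en-1-yl)phenyl]methanol | OCc1ccc(OCOC)c(CC=C(C)C)c1OCC=C
F3 | step 12 | 2-(allyloxy)-1-(bromomethyl)-4-(methoxymethoxy)-3-(3-methylbut-2-en-1-yl)benzene | BrCc1ccc(OCOC)c(CC=C(C)C)c1OCC=C
F4 | step 12 | (S)-4-benzyl-3-{2-[5-(methoxymethoxy)-2,2-dimethyl-2H-chromen-6-yl]acetyl}oxazolidin-2-one | O=C1OC[C@H](Cc2ccccc2)N1C(=O)Cc1ccc2c(c1OCOC)C=CC(C)(C)O2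
F5 | step 12 | (S)-4-benzyl-3-{(S)-3-[2-(allyloxy)-4-(methoxymethoxy)-3-(3-methylbut-2-en-1-yl)phenyl]-2-[5-(methoxymethoxy)-2,2-dimethyl-2H-chromen-6-yl]propanoyl}oxazolidin-2-one | O=C1OC[C@H](Cc2ccccc2)N1C(=O)[C@H](c1ccc2c(c1OCOC)C=CC(C)(C)O2)Cc1ccc(OCOC)c(CC=C(C)C)c1OCC=C
F6 | step 12 | (S)-3-[2-(allyloxy)-4-(methoxymethoxy)-3-(3-methylbut-2-en-1-yl)phenyl]-2-[5-(methoxymethoxy)-2,2-dimethyl-2H-chromen-6-yl]propan-1-ol | OC[C@H](c1ccc2c(c1OCOC)C=CC(C)(C)O2)Cc1ccc(OCOC)c(CC=C(C)C)c1OCC=C
F7 | step 11 | 2-[5-(methoxymethoxy)-2,2-dimethyl-2H-chromen-6-yl]acetaldehyde | O=CCc1ccc2c(c1OCOC)C=CC(C)(C)O2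
F8 | step 11 | (E)-4-{2-[5-(methoxymethoxy)-2,2-dimethyl-2H-chromen-6-yl]vinyl}morpholine | O1CCN(CC1)/C=C/c1ccc2c(c1OCOC)C=CC(C)(C)O2
F9 | step 11 | 4-{7-(methoxymethoxy)-3-[5-(methoxymethoxy)-2,2-dimethyl-2H-chromen-6-yl]-8-(3-methylbut-2-en-1-yl)-2H-chromen-2-yl}morpholine | CC(C)=CCc1c(OCOC)ccc2c1OC(N1CCOCC1)C(c1ccc3c(c1OCOC)C=CC(C)(C)O3)=C2
F0 | step 3 | none | none
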